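**Strategy.** The meso target is a cyclopent-3-ene ring: C1 is the tertiary carbinol carrying the undecanoyl group, C2 and C5 are the acetoxy carbons, and C3=C4 is the alkene. With C5 at the ketone level the ring is a 4,5-dioxygenated cyclopent-2-enone in which the acyl carbon C5 is bonded to the alkene carbon C4; that C4–C5 bond is the disconnection. A rhodium-catalysed intramolecular alkyne hydroacylation forms it and closes the five-membered ring in one operation from an acyclic 2,3-bis(silyloxy)-2-(undec-1-ynyl)pent-4-ynal. Its two oxygen stereocentres are set beforehand by syn-dihydroxylation of an (E)-enediyne ester. The undecynyl group is a masked undecanoyl group, unveiled last by acetate-assisted hydration.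

Key step: step 8

Remark (stereochemistry): the target has a mirror plane through C1 and the midpoint of C3=C4, so chiral intermediates are carried as racemates; names give relative configuration (R*,S*) and SMILES show one enantiomer.
Remark (intermediates): species that exist only bound to a catalytic metal are described in the Why lines and carry no number.

**Step 1**
Reactants: 1 ethyl (triphenylphosphoranylidene)acetate; 2 3-(trimethylsilyl)prop-2-ynal
Product: 4 ethyl (Z)-2-bromo-5-(trimethylsilyl)pent-2-en-4-ynoate, via bromo ylide 3 (not isolated)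
Conditions: NBS, CH2Cl2, −20 °C; then 2, −20 °C to rt
Reagents that add atoms: N-bromosuccinimide, O=C1CCC(=O)N1Br
Why: One-pot ylide halogenation/Wittig olefination: NBS brominates the stabilised ylide 1, succinimide anion deprotonates the salt to bromo ylide 3, and its Wittig reaction with the aldehyde of 2 places the ester trans to the alkynyl group as stabilised ylides do, hence the (Z)-bromoalkene.

**Step 2**
Reactants: 4 ethyl (Z)-2-bromo-5-(trimethylsilyl)pent-2-en-4-ynoate; 5 undec-1-yne
Product: 6 ethyl (E)-5-(trimethylsilyl)-2-(undec-1-yn-1-yl)pent-2-en-4-ynoate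
Conditions: Pd(PPh3)2Cl2 (3 mol %), CuI (5 mol %), Et3N, THF, rt
Reagents that add atoms: none
Why: Sonogashira coupling, in which zerovalent palladium formed in situ inserts into the activated vinyl C–Br bond with retention and the copper acetylide of 5 is transferred, so the undecynyl group takes the place of bromine cis to the silylalkyne.

**Step 3**
Reactants: 6 ethyl (E)-5-(trimethylsilyl)-2-(undec-1-yn-1-yl)pent-2-en-4-ynoate
Product: 7 ethyl (2R*,3S*)-2,3-dihydroxy-5-(trimethylsilyl)-2-(undec-1-yn-1-yl)pent-4-ynoate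
Conditions: OsO4 (5 mol %), NMO, citric acid (1 equiv), t-BuOH/H2O (1:1), rt
Reagents that add atoms: N-methylmorpholine N-oxide, C[N+]1([O-])CCOCC1 (oxygen relayed through osmium tetroxide, O=[Os](=O)(=O)=O); water, O
Why: Catalytic syn-dihydroxylation under the citric acid protocol for electron-poor alkenes adds both oxygens to one face of the only C=C bond (alkynes react far more slowly), so the (E) geometry of 6 fixes both new stereocentres as (2R*,3S*), the relation that places the two oxygens trans on the future ring.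

**Step 4**
Reactants: 7 ethyl (2R*,3S*)-2,3-dihydroxy-5-(trimethylsilyl)-2-(undec-1-yn-1-yl)pent-4-ynoate
Product: 8 ethyl (2R*,3S*)-3-[(tert-butyldimethylsilyl)oxy]-2-hydroxy-5-(trimethylsilyl)-2-(undec-1-yn-1-yl)pent-4-ynoate
Conditions: TBSOTf (1.05 equiv), 2,6-lutidine, CH2Cl2, −78 °C
Reagents that add atoms: tert-butyldimethylsilyl trifluoromethanesulfonate, CC(C)(C)[Si](C)(C)OS(=O)(=O)C(F)(F)F
Why: Silyl triflate silylation at low temperature should take the secondary propargylic hydroxyl and leave the tertiary one, which is flanked by the ester, the alkyne and C3 and is too hindered for one equivalent of the bulky triflate.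

**Step 5**
Reactants: 8 ethyl (2R*,3S*)-3-[(tert-butyldimethylsilyl)oxy]-2-hydroxy-5-(trimethylsilyl)-2-(undec-1-yn-1-yl)pent-4-ynoate
Product: 9 ethyl (2R*,3S*)-3-[(tert-butyldimethylsilyl)oxy]-2-[(triethylsilyl)oxy]-5-(trimethylsilyl)-2-(undec-1-yn-1-yl)pent-4-ynoate
Conditions: TESOTf, 2,6-lutidine, CH2Cl2, 0 °C to rt
Reagents that add atoms: triethylsilyl trifluoromethanesulfonate, CC[Si](CC)(CC)OS(=O)(=O)C(F)(F)F
Why: The smaller, highly reactive triethylsilyl triflate silylates the hindered tertiary α-hydroxy ester, giving an ether that masks this hydroxyl through reduction and ring closure and can later be cleaved beside the tert-butyldimethylsilyl ether.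

**Step 6**
Reactants: 9 ethyl (2R*,3S*)-3-[(tert-butyldimethylsilyl)oxy]-2-[(triethylsilyl)oxy]-5-(trimethylsilyl)-2-(undec-1-yn-1-yl)pent-4-ynoate
Product: 10 ethyl (2R*,3S*)-3-[(tert-butyldimethylsilyl)oxy]-2-[(triethylsilyl)oxy]-2-(undec-1-yn-1-yl)pent-4-ynoate
Conditions: K2CO3 (0.2 equiv), EtOH, 0 °C to rt
Reagents that add atoms: none
Why: Ethoxide-mediated protodesilylation of the alkynylsilane (ethanol matches the ethyl ester) frees the terminal alkyne, while the hindered trialkylsilyl ethers resist catalytic carbonate and the ester α-carbon bears no hydrogen, so nothing can epimerise or eliminate.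

**Step 7**
Reactants: 10 ethyl (2R*,3S*)-3-[(tert-butyldimethylsilyl)oxy]-2-[(triethylsilyl)oxy]-2-(undec-1-yn-1-yl)pent-4-ynoate
Product: 12 (2R*,3S*)-3-[(tert-butyldimethylsilyl)oxy]-2-[(triethylsilyl)oxy]-2-(undec-1-yn-1-yl)pent-4-ynal, via aluminium hemiacetal 11 (not isolated)
Conditions: iBu2AlH (1.2 equiv), CH2Cl2, −78 °C; then MeOH, aq. potassium sodium tartrate (KNaC4H4O6)
Reagents that add atoms: none
Why: Partial ester reduction with iBu2AlH stops at the tetrahedral aluminium hemiacetal 11, which is stable at −78 °C beside the α-silyloxy quaternary carbon and releases the aldehyde only on work-up; the alkynes are not hydroaluminated at this temperature.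

**Step 8**
Reactants: 12 (2R*,3S*)-3-[(tert-butyldimethylsilyl)oxy]-2-[(triethylsilyl)oxy]-2-(undec-1-yn-1-yl)pent-4-ynal
Product: 13 (4S*,5R*)-4-[(tert-butyldimethylsilyl)oxy]-5-[(triethylsilyl)oxy]-5-(undec-1-yn-1-yl)cyclopent-2-en-1-one
Conditions: [Rh(dppe)]2(BF4)2 (5 mol %; from [Rh(nbd)(dppe)]BF4 and H2), acetone, rt
Reagents that add atoms: none
Why: Monovalent rhodium inserts into the formyl C–H bond of 12 to give an acyl hydride of trivalent rhodium; the hydride is transferred to C4 of the bound terminal alkyne in a net trans sense so that rhodium ends on C5, and the six-membered acyl vinyl rhodacycle so formed joins C1 to C5 by reductive elimination and releases monovalent rhodium. The closest known reaction type is the rhodium-catalysed intramolecular trans-hydroacylation of 4-alkynals to cyclopent-2-enones with cationic diphosphine rhodium catalysts, applied here to a terminal alkyne next to a fully substituted α-carbon. The only ring formed, the cyclopentenone, closes in an overall 5-endo-dig mode, both alkyne carbons ending up in the ring. No stereocentre is created: C2 and C3 of 12 reappear as C5 and C4 of 13 with the trans relation of the two silyloxy groups set in step 3, and the quaternary C2 cannot epimerise. The step needs acyl transfer to the terminal C4≡C5 alkyne and not to the undecynyl alkyne, which is secured by ring size, since hydroacylation of the undecynyl alkyne could only close a three- or four-membered ring. It also needs ring closure to outrun decarbonylation and 4-exo closure to an alkylidenecyclobutanone, which the chelating dppe ligand (trans hydrometalation) and the non-enolisable quaternary α-carbon (slow CO extrusion to a tertiary alkyl) are expected to secure.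

**Step 9**
Reactants: 13 (4S*,5R*)-4-[(tert-butyldimethylsilyl)oxy]-5-[(triethylsilyl)oxy]-5-(undec-1-yn-1-yl)cyclopent-2-en-1-one
Product: 14 (4S*,5R*)-4-[(tert-butyldimethylsilyl)oxy]-5-hydroxy-5-(undec-1-yn-1-yl)cyclopent-2-en-1-one
Conditions: HF·pyridine, pyridine, THF, 0 °C
Reagents that add atoms: none
Why: Buffered fluoride cleavage removes the triethylsilyl ether, which is far more labile than the tert-butyldimethylsilyl ether on the hindered C4 oxygen, and leaves the enone untouched; the freed C5 hydroxyl is needed to steer the next step.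

**Step 10**
Reactants: 14 (4S*,5R*)-4-[(tert-butyldimethylsilyl)oxy]-5-hydroxy-5-(undec-1-yn-1-yl)cyclopent-2-en-1-one
Product: 16 (1S*,2R*,5S*)-5-[(tert-butyldimethylsilyl)oxy]-1-(undec-1-yn-1-yl)cyclopent-3-ene-1,2-diol, via alkoxyborohydride 15 (not isolated)
Conditions: Me4NBH(OAc)3, MeCN/AcOH (1:1), −30 to 0 °C
Reagents that add atoms: none
Why: Hydroxyl-directed reduction of the Saksena–Evans type: the tertiary hydroxyl exchanges with an acetate of the reagent to give alkoxyborohydride 15, which delivers hydride to the ketone from the face of that hydroxyl, so the new secondary hydroxyl is trans to the tertiary one and cis to the silyloxy group. The silyl ether on the other oxygen blocks delivery from the opposite face, and the weak hydride does not add in a conjugate sense.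

**Step 11**
Reactants: 16 (1S*,2R*,5S*)-5-[(tert-butyldimethylsilyl)oxy]-1-(undec-1-yn-1-yl)cyclopent-3-ene-1,2-diol
Product: 17 (2R,5S)-1-(undec-1-yn-1-yl)cyclopent-3-ene-1,2,5-triol (meso; both secondary hydroxyls trans to the C1 hydroxyl)
Conditions: Bu4NF, THF, 0 °C to rt
Reagents that add atoms: none
Why: Standard fluoride desilylation removes the remaining silyl ether without touching any stereocentre and gives the meso triol.

**Step 12**
Reactants: 17 (2R,5S)-1-(undec-1-yn-1-yl)cyclopent-3-ene-1,2,5-triol
Product: 18 (1R,3S)-2-hydroxy-2-(undec-1-yn-1-yl)cyclopent-4-ene-1,3-diyl diacetate (meso; hydroxyl trans to both acetoxy groups)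
Conditions: Ac2O, pyridine, CH2Cl2, rt
Reagents that add atoms: acetic anhydride, CC(=O)OC(C)=O
Why: Acetylation without a nucleophilic catalyst esterifies the two secondary allylic hydroxyls and leaves the hindered tertiary propargylic hydroxyl free (chemoselective acylation).

**Step 13**
Reactants: 18 (1R,3S)-2-hydroxy-2-(undec-1-yn-1-yl)cyclopent-4-ene-1,3-diyl diacetate
Product: 19 (1R,3S)-2-hydroxy-2-undecanoylcyclopent-4-ene-1,3-diyl diacetate (meso; both acetoxy groups cis to the undecanoyl group, trans to the hydroxyl)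
Conditions: Ph3PAuNTf2 (5 mol %), H2O (3 equiv), 1,4-dioxane, rt
Reagents that add atoms: water, O
Why: Neighbouring-group-assisted gold-catalysed alkyne hydration: cationic monovalent gold activates the alkyne, the carbonyl oxygen of a cis acetate attacks the ring-bound alkyne carbon (6-exo-dig) to give a 1,3-dioxan-2-ylium vinylgold species, water opens it with return of the acetate to its own oxygen, and protodeauration and tautomerisation leave the ketone on the carbon attached to C1; the two acetates of 18 are equivalent by symmetry.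

**Compound list**

1 | ethyl (triphenylphosphoranylidene)acetate | CCOC(=O)C=P(c1ccccc1)(c1ccccc1)c1ccccc1 | starting material
2 | 3-(trimethylsilyl)prop-2-ynal | C[Si](C)(C)C#CC=O | starting material
3 | ethyl bromo(triphenylphosphoranylidene)acetate (bromo ylide) | CCOC(=O)C(Br)=P(c1ccccc1)(c1ccccc1)c1ccccc1 | intermediate (not isolated)
4 | ethyl (Z)-2-bromo-5-(trimethylsilyl)pent-2-en-4-ynoate | CCOC(=O)/C(Br)=C/C#C[Si](C)(C)C | intermediate
5 | undec-1-yne | C#CCCCCCCCCC | starting material
6 | ethyl (E)-5-(trimethylsilyl)-2-(undec-1-yn-1-yl)pent-2-en-4-ynoate (the two alkynes cis) | CCOC(=O)/C(C#CCCCCCCCCC)=C/C#C[Si](C)(C)C | intermediate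
7 | ethyl (2R*,3S*)-2,3-dihydroxy-5-(trimethylsilyl)-2-(undec-1-yn-1-yl)pent-4-ynoate, racemic | CCCCCCCCCC#C[C@](O)(C(=O)OCC)[C@@H](O)C#C[Si](C)(C)C | intermediate
8 | ethyl (2R*,3S*)-3-[(tert-butyldimethylsilyl)oxy]-2-hydroxy-5-(trimethylsilyl)-2-(undec-1-yn-1-yl)pent-4-ynoate, racemic | CCCCCCCCCC#C[C@](O)(C(=O)OCC)[C@@H](O[Si](C)(C)C(C)(C)C)C#C[Si](C)(C)C | intermediate
9 | ethyl (2R*,3S*)-3-[(tert-butyldimethylsilyl)oxy]-2-[(triethylsilyl)oxy]-5-(trimethylsilyl)-2-(undec-1-yn-1-yl)pent-4-ynoate, racemic | CCCCCCCCCC#C[C@](O[Si](CC)(CC)CC)(C(=O)OCC)[C@@H](O[Si](C)(C)C(C)(C)C)C#C[Si](C)(C)C | intermediate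
10 | ethyl (2R*,3S*)-3-[(tert-butyldimethylsilyl)oxy]-2-[(triethylsilyl)oxy]-2-(undec-1-yn-1-yl)pent-4-ynoate, racemic | CCCCCCCCCC#C[C@](O[Si](CC)(CC)CC)(C(=O)OCC)[C@@H](O[Si](C)(C)C(C)(C)C)C#C | intermediate
11 | O-diisobutylaluminium ethyl hemiacetal of 12 (hemiacetal carbon unassigned) | CCCCCCCCCC#C[C@](O[Si](CC)(CC)CC)(C(OCC)O[Al](CC(C)C)CC(C)C)[C@@H](O[Si](C)(C)C(C)(C)C)C#C | intermediate (not isolated)
12 | (2R*,3S*)-3-[(tert-butyldimethylsilyl)oxy]-2-[(triethylsilyl)oxy]-2-(undec-1-yn-1-yl)pent-4-ynal, racemic | CCCCCCCCCC#C[C@](O[Si](CC)(CC)CC)(C=O)[C@@H](O[Si](C)(C)C(C)(C)C)C#C | intermediate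
13 | (4S*,5R*)-4-[(tert-butyldimethylsilyl)oxy]-5-[(triethylsilyl)oxy]-5-(undec-1-yn-1-yl)cyclopent-2-en-1-one, racemic, silyloxy groups trans | CCCCCCCCCC#C[C@@]1(O[Si](CC)(CC)CC)[C@@H](O[Si](C)(C)C(C)(C)C)C=CC1=O | intermediate
14 | (4S*,5R*)-4-[(tert-butyldimethylsilyl)oxy]-5-hydroxy-5-(undec-1-yn-1-yl)cyclopent-2-en-1-one, racemic | CCCCCCCCCC#C[C@@]1(O)[C@@H](O[Si](C)(C)C(C)(C)C)C=CC1=O | intermediate
15 | tetramethylammonium diacetoxy(hydrido)borate bound through the C5 oxygen of 14 | CCCCCCCCCC#C[C@@]1(O[BH-](OC(C)=O)OC(C)=O)[C@@H](O[Si](C)(C)C(C)(C)C)C=CC1=O.C[N+](C)(C)C | intermediate (not isolated)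
16 | (1S*,2R*,5S*)-5-[(tert-butyldimethylsilyl)oxy]-1-(undec-1-yn-1-yl)cyclopent-3-ene-1,2-diol, racemic | CCCCCCCCCC#C[C@@]1(O)[C@@H](O[Si](C)(C)C(C)(C)C)C=C[C@H]1O | intermediate
17 | (2R,5S)-1-(undec-1-yn-1-yl)cyclopent-3-ene-1,2,5-triol, meso, secondary hydroxyls cis to each other and trans to the C1 hydroxyl | CCCCCCCCCC#C[C@@]1(O)[C@@H](O)C=C[C@H]1O | intermediate
18 | (1R,3S)-2-hydroxy-2-(undec-1-yn-1-yl)cyclopent-4-ene-1,3-diyl diacetate, meso | CCCCCCCCCC#C[C@@]1(O)[C@@H](OC(C)=O)C=C[C@H]1OC(C)=O | intermediate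
19 | (1R,3S)-2-hydroxy-2-undecanoylcyclopent-4-ene-1,3-diyl diacetate, meso | CCCCCCCCCCC(=O)[C@@]1(O)[C@@H](OC(C)=O)C=C[C@H]1OC(C)=O | target

**Totals**

Total step count: 13. Longest linear sequence: 13 steps (from 1 and 2 to 19).

**Steps most likely to fail**

Step 8. The terminal alkyne may be diverted into vinylidene formation or oligomerisation on the cationic rhodium centre, and the congested acyl rhodium hydride may lose CO before it adds across the alkyne. The fallback makes the same C–C bond by a vinylchromium addition and sets out from 10. The terminal alkyne would be iodinated (NIS, cat. AgNO3, acetone) to the iodoalkyne ester F1. Diimide (2-nitrobenzenesulfonylhydrazide, Et3N) would reduce the iodoalkyne, faster than the hindered internal alkyne, to the (Z)-iodoalkene ester F2. iBu2AlH at −78 °C would give the (Z)-iodoalkenal F3, and an intramolecular Nozaki–Hiyama–Kishi reaction (CrCl2, cat. NiCl2, DMF) would close the ring to the cyclopentenol F4. Dess–Martin periodinane would then oxidise F4, and the route is rejoined at 13.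

Step 13. Water may add without acetate participation to the distal alkyne carbon, or the tertiary propargylic alcohol may ionise and rearrange in the Meyer–Schuster sense. The fallback places oxygen on the ring-bound alkyne carbon by tethered hydrosilylation and sets out from 17. 1,1,3,3-Tetramethyldisilazane would convert both secondary hydroxyls into dimethylsilyl ethers, giving the bis(dimethylsilyl) ether F5. Pt2(dvds)3 (dvds = 1,3-divinyltetramethyldisiloxane) would catalyse intramolecular syn-hydrosilylation (5-exo-dig) from one of the two equivalent silyl ethers to the alkylidene oxasilolane F6. Tamao–Fleming oxidation (H2O2, KF, KHCO3, THF/MeOH) would turn the C–Si bond into the ketone and strip the second silyl group, giving the keto triol F7. Ac2O/pyridine would acetylate its two secondary hydroxyls, and the route is rejoined at 19.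

Step 3. Osmylation of the electron-poor, doubly alkynylated alkene may be slow, and oxidation of the alkynes may then compete. The fallback sets the same two stereocentres by a Felkin–Anh addition and sets out from 2. Commercial ethyl 1,3-dithiane-2-carboxylate would be deprotonated (LiN(iPr)2, THF, −78 °C) to the lithium enolate F8, which adds to 2 to give the dithiane aldol F9. Silylation (TBSOTf, 2,6-lutidine) would give the silyl ether F10, and oxidative hydrolysis of the dithiane (PhI(OCOCF3)2, aqueous MeCN) would give the α-keto ester F11. Lithium undec-1-yn-1-ide F12 (from 5 and n-BuLi) would then be added at −78 °C. Attack anti to the silyloxy group and past the hydrogen should give the (2R*,3S*) hydroxy ester, and the route is rejoined at 8.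

**Further compounds**

F1 | step 8 | ethyl (2R*,3S*)-3-[(tert-butyldimethylsilyl)oxy]-5-iodo-2-[(triethylsilyl)oxy]-2-(undec-1-yn-1-yl)pent-4-ynoate | CCCCCCCCCC#C[C@](O[Si](CC)(CC)CC)(C(=O)OCC)[C@@H](O[Si](C)(C)C(C)(C)C)C#CI
F2 | step 8 | ethyl (2R*,3S*,4Z)-3-[(tert-butyldimethylsilyl)oxy]-5-iodo-2-[(triethylsilyl)oxy]-2-(undec-1-yn-1-yl)pent-4-enoate | CCCCCCCCCC#C[C@](O[Si](CC)(CC)CC)(C(=O)OCC)[C@@H](O[Si](C)(C)C(C)(C)C)/C=C\I
F3 | step 8 | (2R*,3S*,4Z)-3-[(tert-butyldimethylsilyl)oxy]-5-iodo-2-[(triethylsilyl)oxy]-2-(undec-1-yn-1-yl)pent-4-enal | CCCCCCCCCC#C[C@](O[Si](CC)(CC)CC)(C=O)[C@@H](O[Si](C)(C)C(C)(C)C)/C=C\I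
F4 | step 8 | 4-[(tert-butyldimethylsilyl)oxy]-5-[(triethylsilyl)oxy]-5-(undec-1-yn-1-yl)cyclopent-2-en-1-ol (silyloxy groups trans, C1 epimers) | CCCCCCCCCC#C[C@@]1(O[Si](CC)(CC)CC)[C@@H](O[Si](C)(C)C(C)(C)C)C=CC1O
F5 | step 13 | (2R,5S)-2,5-bis[(dimethylsilyl)oxy]-1-(undec-1-yn-1-yl)cyclopent-3-en-1-ol | CCCCCCCCCC#C[C@@]1(O)[C@@H](O[SiH](C)C)C=C[C@H]1O[SiH](C)C
F6 | step 13 | cis-fused 2-oxa-3-silabicyclo[3.3.0]oct-7-ene with 3,3-dimethyl, (E)-4-decylidene, 5-hydroxy and 6-[(dimethylsilyl)oxy] groups | CCCCCCCCC/C=C1\[C@@]2(O)[C@@H](O[Si]1(C)C)C=C[C@H]2O[SiH](C)C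
F7 | step 13 | 1-[(2R,5S)-1,2,5-trihydroxycyclopent-3-en-1-yl]undecan-1-one (meso) | CCCCCCCCCCC(=O)[C@@]1(O)[C@@H](O)C=C[C@H]1O
F8 | step 3 | lithium enolate of ethyl 1,3-dithiane-2-carboxylate | CCOC([O-])=C1SCCCS1.[Li+]
F9 | step 3 | ethyl 2-[1-hydroxy-3-(trimethylsilyl)prop-2-yn-1-yl]-1,3-dithiane-2-carboxylate (racemic) | CCOC(=O)C1(SCCCS1)[C@@H](O)C#C[Si](C)(C)C
F10 | step 3 | ethyl 2-{1-[(tert-butyldimethylsilyl)oxy]-3-(trimethylsilyl)prop-2-yn-1-yl}-1,3-dithiane-2-carboxylate (racemic) | CCOC(=O)C1(SCCCS1)[C@@H](O[Si](C)(C)C(C)(C)C)C#C[Si](C)(C)C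
F11 | step 3 | ethyl 3-[(tert-butyldimethylsilyl)oxy]-2-oxo-5-(trimethylsilyl)pent-4-ynoate (racemic) | CCOC(=O)C(=O)[C@@H](O[Si](C)(C)C(C)(C)C)C#C[Si](C)(C)C
F12 | step 3 | lithium undec-1-yn-1-ide | [Li+].[C-]#CCCCCCCCCC
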